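**Strategy.** Everything rests on forming the lactone O–C6 bond by alkylation of the C12 carboxylate at C6, not by acylation of a C6 alcohol. C6, the oxygen-bearing carbon of the five-membered lactone ring (O–C6–C7–C11–C12), is a secondary allylic carbon beside C7, which carries the acrylic acid. A γ-hydroxy acid whose C6 hydroxyl is epimeric to the target therefore closes by Mitsunobu 5-exo-tet displacement with inversion. In one operation this closes the α-methylene-γ-lactone, sets the trans C6/C7 ring fusion and spares the epoxyangelate. The precursor is the acyclic syn adduct of an indium Barbier coupling between acrolein and a (Z)-2-(bromomethyl)enoate bearing the C8 ester. Ring-closing metathesis then forms the Z-C4=C5 bond of the ten-membered ring.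

Key step: step 15

Remark: germacrane numbering is used for locants (lactone oxygen on C6, ester on C8, hydroxyl on C2, exo-methylene C13 on C11); but-2-ynal and (R)-PMB glycidyl ether are taken as purchasable.

Step 1
Reactants: 1 angelic acid [(2Z)-2-methylbut-2-enoic acid]
Product: 2 (2Z)-2-methylbut-2-en-1-ol
Conditions: LiAlH4, Et2O, 0 °C → rt
Reagents that add atoms: none
Why: Hydride reduction of the carboxylic acid by LiAlH4 should give the primary allylic alcohol, with the trisubstituted alkene and its Z geometry untouched.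

Step 2
Reactants: 2 (2Z)-2-methylbut-2-en-1-ol
Product: 3 [(2S,3R)-2,3-dimethyloxiran-2-yl]methanol
Conditions: Ti(OiPr)4 (cat.), L-(+)-DET (cat.), t-BuOOH, 4 Å MS, CH2Cl2, −20 °C
Reagents that add atoms: tert-butyl hydroperoxide, CC(C)(C)OO
Why: Sharpless asymmetric epoxidation; with L-(+)-DET the oxygen should be delivered to the face that gives the (2S,3R)-epoxy alcohol, and syn addition turns the Z geometry into the cis relation of CH2OH and the C3 methyl group.

Step 3
Reactants: 3 [(2S,3R)-2,3-dimethyloxiran-2-yl]methanol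
Product: 4 (2R,3R)-2,3-dimethyloxirane-2-carboxylic acid
Conditions: RuCl3 (cat.), NaIO4, CCl4/MeCN/H2O, rt
Reagents that add atoms: water, O
Why: Catalytic RuO4 oxidation (Sharpless conditions) takes the primary alcohol to the acid without touching the epoxide; C2 is fully substituted and cannot epimerise (its descriptor changes from S to R by priority only).

Step 4
Reactants: 5 but-2-ynal
Product: 6 (4S)-6-methylhept-6-en-2-yn-4-ol
Conditions: (−)-Ipc2BOMe, 2-methylallylmagnesium chloride, Et2O, −78 °C → rt; then 5, −78 °C; then NaOH, H2O2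
Reagents that add atoms: 2-methylallylmagnesium chloride, C=C(C)C[Mg]Cl
Why: Brown asymmetric methallylation through a closed chair transition state; the reagent from (−)-Ipc2BOMe should add to the Si face of the ynal and set the C2 carbinol as S.

Step 5
Reactants: 6 (4S)-6-methylhept-6-en-2-yn-4-ol
Product: 8 (2Z,4S)-2-iodo-6-methylhepta-2,6-dien-4-ol, via cyclic alkenylalanate 7 (not isolated)
Conditions: Red-Al, THF, 0 °C → rt; then I2, −78 °C
Reagents that add atoms: iodine, II
Why: Hydroxyl-directed trans-hydroalumination of the propargylic alcohol places aluminium on the methyl-bearing carbon in a five-membered alanate, and iodinolysis with retention should give the (Z)-vinyl iodide that fixes the later C1=C10 geometry.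

Step 6
Reactants: 8 (2Z,4S)-2-iodo-6-methylhepta-2,6-dien-4-ol
Product: 9 tert-butyl{[(2Z,4S)-2-iodo-6-methylhepta-2,6-dien-4-yl]oxy}dimethylsilane
Conditions: TBSCl, imidazole, DMF, rt
Reagents that add atoms: tert-butyldimethylsilyl chloride, CC(C)(C)[Si](C)(C)Cl
Why: Standard silylation of the secondary allylic alcohol; the TBS ether masks O2 through the organolithium, Mitsunobu and metathesis steps.

Step 7
Reactants: 9 tert-butyl{[(2Z,4S)-2-iodo-6-methylhepta-2,6-dien-4-yl]oxy}dimethylsilane; 10 (R)-2-{[(4-methoxybenzyl)oxy]methyl}oxirane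
Product: 12 (2R,4Z,6S)-6-[(tert-butyldimethylsilyl)oxy]-1-[(4-methoxybenzyl)oxy]-4,8-dimethylnona-4,8-dien-2-ol, via alkenyllithium 11 (not isolated)
Conditions: t-BuLi (2.1 equiv), Et2O, −78 °C; then 10, BF3·OEt2, −78 °C
Reagents that add atoms: none
Why: Iodine–lithium exchange with retention of alkene geometry (kept at −78 °C to prevent 1,4-silyl migration), then BF3-promoted SN2 opening of the terminal epoxide at CH2, should form C9–C10; the C8 stereocentre is bought with the epoxide and is not touched.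

Step 8
Reactants: 12 (2R,4Z,6S)-6-[(tert-butyldimethylsilyl)oxy]-1-[(4-methoxybenzyl)oxy]-4,8-dimethylnona-4,8-dien-2-ol; 4 (2R,3R)-2,3-dimethyloxirane-2-carboxylic acid
Product: 14 (2R,4Z,6S)-6-[(tert-butyldimethylsilyl)oxy]-1-[(4-methoxybenzyl)oxy]-4,8-dimethylnona-4,8-dien-2-yl (2R,3R)-2,3-dimethyloxirane-2-carboxylate, via mixed anhydride 13 (not isolated)
Conditions: 4, 2,4,6-trichlorobenzoyl chloride, Et3N, THF, rt; then 12, DMAP, toluene, rt
Reagents that add atoms: none
Why: Yamaguchi esterification of the secondary alcohol with the hindered epoxy acid through the mixed anhydride; retention at C8, and the acid has no α-hydrogen to epimerise.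

Step 9
Reactants: 14 (2R,4Z,6S)-6-[(tert-butyldimethylsilyl)oxy]-1-[(4-methoxybenzyl)oxy]-4,8-dimethylnona-4,8-dien-2-yl (2R,3R)-2,3-dimethyloxirane-2-carboxylate
Product: 15 (2R,4Z,6S)-6-[(tert-butyldimethylsilyl)oxy]-1-hydroxy-4,8-dimethylnona-4,8-dien-2-yl (2R,3R)-2,3-dimethyloxirane-2-carboxylate
Conditions: DDQ, CH2Cl2/pH 7 buffer, 0 °C
Reagents that add atoms: none
Why: Oxidative cleavage of the PMB ether by DDQ under buffered conditions should leave the silyl ether, the alkenes and the epoxy ester intact.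

Step 10
Reactants: 15 (2R,4Z,6S)-6-[(tert-butyldimethylsilyl)oxy]-1-hydroxy-4,8-dimethylnona-4,8-dien-2-yl (2R,3R)-2,3-dimethyloxirane-2-carboxylate
Product: 16 (2R,4Z,6S)-6-[(tert-butyldimethylsilyl)oxy]-4,8-dimethyl-1-oxonona-4,8-dien-2-yl (2R,3R)-2,3-dimethyloxirane-2-carboxylate
Conditions: Dess–Martin periodinane, NaHCO3, CH2Cl2, 0 °C → rt
Reagents that add atoms: none
Why: Dess–Martin oxidation under buffered, non-basic conditions should give the α-acyloxy aldehyde without epimerisation at C8; it is used without purification.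

Step 11
Reactants: 16 (2R,4Z,6S)-6-[(tert-butyldimethylsilyl)oxy]-4,8-dimethyl-1-oxonona-4,8-dien-2-yl (2R,3R)-2,3-dimethyloxirane-2-carboxylate; 17 allyl acrylate
Product: 18 allyl (4R,6Z,8S)-8-[(tert-butyldimethylsilyl)oxy]-4-{[(2R,3R)-2,3-dimethyloxirane-2-carbonyl]oxy}-3-hydroxy-6,10-dimethyl-2-methylideneundeca-6,10-dienoate (both C3 epimers)
Conditions: DABCO (1 equiv), 17 (excess, neat), rt
Reagents that add atoms: none
Why: Morita–Baylis–Hillman reaction of the activated α-oxygenated aldehyde installs C11–C13 on C7; the new C7 carbinol forms as a mixture, which does not matter because it is removed in step 12.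

Step 12
Reactants: 18 allyl (4R,6Z,8S)-8-[(tert-butyldimethylsilyl)oxy]-4-{[(2R,3R)-2,3-dimethyloxirane-2-carbonyl]oxy}-3-hydroxy-6,10-dimethyl-2-methylideneundeca-6,10-dienoate
Product: 19 allyl (2Z,4R,6Z,8S)-2-(bromomethyl)-8-[(tert-butyldimethylsilyl)oxy]-4-{[(2R,3R)-2,3-dimethyloxirane-2-carbonyl]oxy}-6,10-dimethylundeca-2,6,10-trienoate
Conditions: NBS, Me2S, CH2Cl2, −20 °C → rt
Reagents that add atoms: N-bromosuccinimide, O=C1CCC(=O)N1Br
Why: Corey–Kim-type activation of the allylic alcohol and SN2′ delivery of bromide should give the 2-(bromomethyl)enoate with the thermodynamically preferred Z geometry (ester trans to the C8 substituent).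

Step 13
Reactants: 19 allyl (2Z,4R,6Z,8S)-2-(bromomethyl)-8-[(tert-butyldimethylsilyl)oxy]-4-{[(2R,3R)-2,3-dimethyloxirane-2-carbonyl]oxy}-6,10-dimethylundeca-2,6,10-trienoate; 20 acrolein
Product: 22 allyl (3S,4R,6Z,8S)-8-[(tert-butyldimethylsilyl)oxy]-4-{[(2R,3R)-2,3-dimethyloxirane-2-carbonyl]oxy}-3-[(1S)-1-hydroxyprop-2-en-1-yl]-6,10-dimethyl-2-methylideneundeca-6,10-dienoate, via allylindium species 21 (not isolated)
Conditions: In powder (2 equiv), 20 (3 equiv), THF/H2O, rt
Reagents that add atoms: none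
Why: Indium-mediated Barbier allylation (SE2′ through a closed six-membered transition state) should join C6 and C7; the γ-substituent cis to CH2In gives the syn C6/C7 pair, and allylic 1,3-strain (H8 eclipsing the alkene) should direct acrolein anti to the C9 branch, on the face carrying the acyloxy group, which sets C7 as in the target and C6 epimeric to it.

Step 14
Reactants: 22 allyl (3S,4R,6Z,8S)-8-[(tert-butyldimethylsilyl)oxy]-4-{[(2R,3R)-2,3-dimethyloxirane-2-carbonyl]oxy}-3-[(1S)-1-hydroxyprop-2-en-1-yl]-6,10-dimethyl-2-methylideneundeca-6,10-dienoate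
Product: 23 (3S,4R,6Z,8S)-8-[(tert-butyldimethylsilyl)oxy]-4-{[(2R,3R)-2,3-dimethyloxirane-2-carbonyl]oxy}-3-[(1S)-1-hydroxyprop-2-en-1-yl]-6,10-dimethyl-2-methylideneundeca-6,10-dienoic acid
Conditions: Pd(PPh3)4 (cat.), N-methylaniline, THF, rt; pH 5 work-up
Reagents that add atoms: none
Why: Pd(0)-catalysed allyl transfer to N-methylaniline (Tsuji–Trost deallylation) frees the acid under neutral conditions, so the epoxyangelate, the silyl ether and the open γ-hydroxy acid (no acid-catalysed acyl lactonisation) should survive.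

Step 15
Reactants: 23 (3S,4R,6Z,8S)-8-[(tert-butyldimethylsilyl)oxy]-4-{[(2R,3R)-2,3-dimethyloxirane-2-carbonyl]oxy}-3-[(1S)-1-hydroxyprop-2-en-1-yl]-6,10-dimethyl-2-methylideneundeca-6,10-dienoic acid
Product: 25 (1R,3Z,5S)-5-[(tert-butyldimethylsilyl)oxy]-1-[(2R,3R)-2-ethenyl-4-methylidene-5-oxooxolan-3-yl]-3,7-dimethylocta-3,7-dien-1-yl (2R,3R)-2,3-dimethyloxirane-2-carboxylate, via alkoxyphosphonium carboxylate 24 (not isolated)
Conditions: PPh3, DIAD, toluene (0.005 M), 0 °C → rt
Reagents that add atoms: none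
Why: The PPh3/DIAD betaine deprotonates the acid and turns the C6 hydroxyl into an alkoxyphosphonium leaving group, and the C12 carboxylate oxygen then displaces Ph3PO at C6 by SN2. The closest known reaction type is the intramolecular Mitsunobu lactonisation of γ-hydroxy acids with inversion. The lactone ring closes in the 5-exo-tet mode. No new stereocentre is created; C6 is inverted stereospecifically (S in 23, R in 25), so the syn C6/C7 pair from step 13 becomes the trans ring fusion, with C7 and C8 as spectators. The step needs alkyl–oxygen closure with inversion to win over acyl–oxygen closure with retention, over SN2′ attack at the vinyl terminus and over elimination towards C7. This should be secured by the unhindered allylic C6 carbinol, the high effective molarity of five-ring closure, low temperature and dilution, and the absence of any other free hydroxyl (O2 silylated, O8 acylated).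

Step 16
Reactants: 25 (1R,3Z,5S)-5-[(tert-butyldimethylsilyl)oxy]-1-[(2R,3R)-2-ethenyl-4-methylidene-5-oxooxolan-3-yl]-3,7-dimethylocta-3,7-dien-1-yl (2R,3R)-2,3-dimethyloxirane-2-carboxylate
Product: 26 (3aR,4R,6Z,8S,10Z,11aR)-8-[(tert-butyldimethylsilyl)oxy]-6,10-dimethyl-3-methylidene-2-oxo-2,3,3a,4,5,8,9,11a-octahydrocyclodeca[b]furan-4-yl (2R,3R)-2,3-dimethyloxirane-2-carboxylate
Conditions: Grubbs II (15 mol%), toluene (1 mM), 80 °C
Reagents that add atoms: none
Why: Ring-closing metathesis of the vinyl and 2-methylallyl termini with loss of ethylene should give the trisubstituted C4=C5 alkene as the Z isomer, expected to be the less strained partner of the existing Z-C1(10) alkene in the lactone-fused ten-membered ring; the electron-poor exo-methylene and the trisubstituted alkene are spectators.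

Step 17
Reactants: 26 (3aR,4R,6Z,8S,10Z,11aR)-8-[(tert-butyldimethylsilyl)oxy]-6,10-dimethyl-3-methylidene-2-oxo-2,3,3a,4,5,8,9,11a-octahydrocyclodeca[b]furan-4-yl (2R,3R)-2,3-dimethyloxirane-2-carboxylate
Product: 27 (3aR,4R,6Z,8S,10Z,11aR)-8-hydroxy-6,10-dimethyl-3-methylidene-2-oxo-2,3,3a,4,5,8,9,11a-octahydrocyclodeca[b]furan-4-yl (2R,3R)-2,3-dimethyloxirane-2-carboxylate
Conditions: HF·pyridine, pyridine/THF, 0 °C → rt
Reagents that add atoms: none
Why: Pyridine-buffered HF should cleave the allylic TBS ether under conditions that the epoxy ester and the α-methylene lactone tolerate, releasing the C2 hydroxyl with its configuration unchanged.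

**Compound list**

1 | angelic acid, (2Z)-2-methylbut-2-enoic acid | C/C=C(/C)C(=O)O | starting material
2 | (2Z)-2-methylbut-2-en-1-ol | C/C=C(/C)CO | intermediate
3 | [(2S,3R)-2,3-dimethyloxiran-2-yl]methanol | OC[C@]1(C)O[C@@H]1C | intermediate
4 | (2R,3R)-2,3-dimethyloxirane-2-carboxylic acid | OC(=O)[C@]1(C)O[C@@H]1C | intermediate
5 | but-2-ynal | CC#CC=O | starting material
6 | (4S)-6-methylhept-6-en-2-yn-4-ol | C=C(C)C[C@H](O)C#CC | intermediate
7 | sodium cyclic alkenylalanate from 6 (five-membered O–Al ring, Al on the methyl-bearing alkene carbon, two 2-methoxyethoxy ligands) | C=C(C)C[C@H]1C=C(C)[Al-](OCCOC)(OCCOC)O1.[Na+] | intermediate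
8 | (2Z,4S)-2-iodo-6-methylhepta-2,6-dien-4-ol | C=C(C)C[C@H](O)/C=C(/C)I | intermediate
9 | tert-butyl{[(2Z,4S)-2-iodo-6-methylhepta-2,6-dien-4-yl]oxy}dimethylsilane | C=C(C)C[C@H](O[Si](C)(C)C(C)(C)C)/C=C(/C)I | intermediate
10 | (R)-2-{[(4-methoxybenzyl)oxy]methyl}oxirane | COc1ccc(COC[C@H]2CO2)cc1 | starting material
11 | (Z)-alkenyllithium from 9 (Li in place of I, geometry retained) | C=C(C)C[C@H](O[Si](C)(C)C(C)(C)C)/C=C(/C)[Li] | intermediate
12 | (2R,4Z,6S)-6-[(tert-butyldimethylsilyl)oxy]-1-[(4-methoxybenzyl)oxy]-4,8-dimethylnona-4,8-dien-2-ol | C=C(C)C[C@H](O[Si](C)(C)C(C)(C)C)/C=C(/C)C[C@@H](O)COCc1ccc(OC)cc1 | intermediate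
13 | mixed anhydride of 4 with 2,4,6-trichlorobenzoic acid | O=C(OC(=O)[C@]1(C)O[C@@H]1C)c2c(Cl)cc(Cl)cc2Cl | intermediate
14 | (2R,4Z,6S)-6-[(tert-butyldimethylsilyl)oxy]-1-[(4-methoxybenzyl)oxy]-4,8-dimethylnona-4,8-dien-2-yl (2R,3R)-2,3-dimethyloxirane-2-carboxylate | C=C(C)C[C@H](O[Si](C)(C)C(C)(C)C)/C=C(/C)C[C@@H](OC(=O)[C@]1(C)O[C@@H]1C)COCc2ccc(OC)cc2 | intermediate
15 | (2R,4Z,6S)-6-[(tert-butyldimethylsilyl)oxy]-1-hydroxy-4,8-dimethylnona-4,8-dien-2-yl (2R,3R)-2,3-dimethyloxirane-2-carboxylate | C=C(C)C[C@H](O[Si](C)(C)C(C)(C)C)/C=C(/C)C[C@@H](OC(=O)[C@]1(C)O[C@@H]1C)CO | intermediate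
16 | (2R,4Z,6S)-6-[(tert-butyldimethylsilyl)oxy]-4,8-dimethyl-1-oxonona-4,8-dien-2-yl (2R,3R)-2,3-dimethyloxirane-2-carboxylate | C=C(C)C[C@H](O[Si](C)(C)C(C)(C)C)/C=C(/C)C[C@@H](OC(=O)[C@]1(C)O[C@@H]1C)C=O | intermediate
17 | allyl acrylate | C=CC(=O)OCC=C | starting material
18 | allyl (4R,6Z,8S)-8-[(tert-butyldimethylsilyl)oxy]-4-{[(2R,3R)-2,3-dimethyloxirane-2-carbonyl]oxy}-3-hydroxy-6,10-dimethyl-2-methylideneundeca-6,10-dienoate (C3 epimers) | C=C(C)C[C@H](O[Si](C)(C)C(C)(C)C)/C=C(/C)C[C@@H](OC(=O)[C@]1(C)O[C@@H]1C)C(O)C(=C)C(=O)OCC=C | intermediate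
19 | allyl (2Z,4R,6Z,8S)-2-(bromomethyl)-8-[(tert-butyldimethylsilyl)oxy]-4-{[(2R,3R)-2,3-dimethyloxirane-2-carbonyl]oxy}-6,10-dimethylundeca-2,6,10-trienoate | C=C(C)C[C@H](O[Si](C)(C)C(C)(C)C)/C=C(/C)C[C@@H](OC(=O)[C@]1(C)O[C@@H]1C)/C=C(\CBr)C(=O)OCC=C | intermediate
20 | acrolein | C=CC=O | starting material
21 | allylindium species from 19 (In in place of Br, drawn as the dibromide) | C=C(C)C[C@H](O[Si](C)(C)C(C)(C)C)/C=C(/C)C[C@@H](OC(=O)[C@]1(C)O[C@@H]1C)/C=C(\C[In](Br)Br)C(=O)OCC=C | intermediate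
22 | allyl (3S,4R,6Z,8S)-8-[(tert-butyldimethylsilyl)oxy]-4-{[(2R,3R)-2,3-dimethyloxirane-2-carbonyl]oxy}-3-[(1S)-1-hydroxyprop-2-en-1-yl]-6,10-dimethyl-2-methylideneundeca-6,10-dienoate | C=C(C)C[C@H](O[Si](C)(C)C(C)(C)C)/C=C(/C)C[C@@H](OC(=O)[C@]1(C)O[C@@H]1C)[C@H]([C@@H](O)C=C)C(=C)C(=O)OCC=C | intermediate
23 | (3S,4R,6Z,8S)-8-[(tert-butyldimethylsilyl)oxy]-4-{[(2R,3R)-2,3-dimethyloxirane-2-carbonyl]oxy}-3-[(1S)-1-hydroxyprop-2-en-1-yl]-6,10-dimethyl-2-methylideneundeca-6,10-dienoic acid | C=C(C)C[C@H](O[Si](C)(C)C(C)(C)C)/C=C(/C)C[C@@H](OC(=O)[C@]1(C)O[C@@H]1C)[C@H]([C@@H](O)C=C)C(=C)C(=O)O | intermediate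
24 | alkoxyphosphonium carboxylate of 23 (Ph3P+ on O6, carboxylate at C12) | C=C(C)C[C@H](O[Si](C)(C)C(C)(C)C)/C=C(/C)C[C@@H](OC(=O)[C@]1(C)O[C@@H]1C)[C@H]([C@@H](O[P+](c2ccccc2)(c3ccccc3)c4ccccc4)C=C)C(=C)C(=O)[O-] | intermediate
25 | (1R,3Z,5S)-5-[(tert-butyldimethylsilyl)oxy]-1-[(2R,3R)-2-ethenyl-4-methylidene-5-oxooxolan-3-yl]-3,7-dimethylocta-3,7-dien-1-yl (2R,3R)-2,3-dimethyloxirane-2-carboxylate | C=C(C)C[C@H](O[Si](C)(C)C(C)(C)C)/C=C(/C)C[C@@H](OC(=O)[C@]1(C)O[C@@H]1C)[C@@H]2[C@@H](C=C)OC(=O)C2=C | intermediate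
26 | (3aR,4R,6Z,8S,10Z,11aR)-8-[(tert-butyldimethylsilyl)oxy]-6,10-dimethyl-3-methylidene-2-oxo-2,3,3a,4,5,8,9,11a-octahydrocyclodeca[b]furan-4-yl (2R,3R)-2,3-dimethyloxirane-2-carboxylate | C=C1C(=O)O[C@@H]2/C=C(/C)C[C@H](O[Si](C)(C)C(C)(C)C)/C=C(/C)C[C@@H](OC(=O)[C@]3(C)O[C@@H]3C)[C@@H]12 | intermediate
27 | (3aR,4R,6Z,8S,10Z,11aR)-8-hydroxy-6,10-dimethyl-3-methylidene-2-oxo-2,3,3a,4,5,8,9,11a-octahydrocyclodeca[b]furan-4-yl (2R,3R)-2,3-dimethyloxirane-2-carboxylate | C=C1C(=O)O[C@@H]2/C=C(/C)C[C@H](O)/C=C(/C)C[C@@H](OC(=O)[C@]3(C)O[C@@H]3C)[C@@H]12 | target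

**Count.** Total: 17 steps. Longest linear sequence: 14 steps (5 → 27, steps 4–17); steps 1–3 make the acid 4 that enters at step 8.

**Steps most likely to fail**

Step 13. The facial selectivity of the allylindium addition with respect to the C8 stereocentre rests on a conformational model and may be low or reversed, which would give the C6,C7-bis-epimeric series. The syn selectivity may also erode with the small aldehyde. The fallback replaces substrate control by catalyst control and sets out from 18. Acetylation (Ac2O, DMAP) gives the Baylis–Hillman acetate F1. Pd-catalysed borylation with B2pin2 at the methylene terminus gives the allyl boronate F2 (CH2Bpin cis to C8). Allylboration of acrolein catalysed by a chiral phosphoric acid follows; the TRIP enantiomer is chosen to direct attack to the Re face of acrolein, (R)-TRIP by analogy with benzaldehyde. This reaction proceeds through a closed chair transition state, so the boronate geometry gives the syn pair and the catalyst fixes the aldehyde face. Aqueous work-up gives 22, where the route is rejoined.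

Step 16. The ten-membered ring closure on the trans-lactone may lose to intermolecular metathesis, or may give the 4E isomer. The fallback changes the order of ring formation and sets out from 23. Metathesis is run on the conformationally freer hydroxy acid to give the macrocyclic (Z,Z) seco acid F3. The Mitsunobu lactonisation is then carried out on F3 as a transannular 5-exo-tet closure with inversion at C6. This gives 26 directly, where the route is rejoined.

Step 11. The α-acyloxy aldehyde may epimerise at C8, or the epoxyangelate may migrate to the new C7 hydroxyl, during the slow amine-catalysed reaction. The fallback avoids the amine and sets out from 16. [1-(Allyloxycarbonyl)vinyl]diisobutylaluminium F4 is generated from allyl propiolate with DIBAL-H and NMO. It is added to 16 at 0 °C (vinylalumination) and should give 18 after a cold, neutral work-up, where the route is rejoined.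

**Further compounds**

F1 | step 13 | allyl (4R,6Z,8S)-3-acetoxy-8-[(tert-butyldimethylsilyl)oxy]-4-{[(2R,3R)-2,3-dimethyloxirane-2-carbonyl]oxy}-6,10-dimethyl-2-methylideneundeca-6,10-dienoate (C3 epimers) | C=C(C)C[C@H](O[Si](C)(C)C(C)(C)C)/C=C(/C)C[C@@H](OC(=O)[C@]1(C)O[C@@H]1C)C(OC(C)=O)C(=C)C(=O)OCC=C
F2 | step 13 | allyl (2E,4R,6Z,8S)-8-[(tert-butyldimethylsilyl)oxy]-4-{[(2R,3R)-2,3-dimethyloxirane-2-carbonyl]oxy}-6,10-dimethyl-2-[(4,4,5,5-tetramethyl-1,3,2-dioxaborolan-2-yl)methyl]undeca-2,6,10-trienoate | C=C(C)C[C@H](O[Si](C)(C)C(C)(C)C)/C=C(/C)C[C@@H](OC(=O)[C@]1(C)O[C@@H]1C)/C=C(\CB2OC(C)(C)C(C)(C)O2)C(=O)OCC=C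
F3 | step 16 | macrocyclic seco acid, 2-[(1S,2S,3Z,6S,7Z,10R)-6-[(tert-butyldimethylsilyl)oxy]-10-{[(2R,3R)-2,3-dimethyloxirane-2-carbonyl]oxy}-2-hydroxy-4,8-dimethylcyclodeca-3,7-dien-1-yl]prop-2-enoic acid | C=C(C(=O)O)[C@H]1[C@@H](O)/C=C(/C)C[C@H](O[Si](C)(C)C(C)(C)C)/C=C(/C)C[C@H]1OC(=O)[C@]2(C)O[C@@H]2C
F4 | step 11 | [1-(allyloxycarbonyl)vinyl]diisobutylaluminium | C=C(C(=O)OCC=C)[Al](CC(C)C)CC(C)C
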